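The readings are simulated for substances that don't exist, noise included.

Blue stands at 28% of target after 40.0 h, and that is the number I start from for the two flasks I am handing over.

all flasks: starting material 0.010 M
- blue: second substrate 2.2 mM; third substrate 0.050 M (fed, over 25 h); solid reagent 0.020 M; run made earlier; the fed solution adds 0.25 times the starting volume
- ochre: second substrate 4.2 mM; third substrate 0.050 M (fed, over 25 h); solid reagent 0.020 M; run made earlier; the fed solution adds 0.25 times the starting volume
- north-west: second substrate 5.00 mM; third substrate 0.0500 M (fed, over 25 h); solid reagent 0.0200 M; the fed solution adds 0.25 times the starting volume; time 40 h
- west: second substrate 3.00 mM; third substrate 0.0500 M; solid reagent 0.0200 M; everything together at the start, the whole solution of third substrate included, so that from the start the volume is larger by 0.25 times the starting volume; time 25 h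

| run | time / h | target / % |
|---|---|---|
| blue | 2.50 | 2 |
| blue | 8.00 | 3 |
| blue | 15.0 | 5 |
| blue | 20.0 | 14 |
| blue | 30.0 | 19 |
| blue | 40.0 | 28 |
| ochre | 2.50 | 0 |
| ochre | 8.00 | 1 |
| ochre | 15.0 | 5 |
| ochre | 20.0 | 11 |
| ochre | 30.0 | 16 |
| ochre | 40.0 | 23 |

(each reading ± 1.5 percentage points)

* the flask that ends with the higher amount of target, in percent of the starting material charged, or "neither" when 2 percentage points or less lies between them (north-west / west / neither)
* final target, as a percentage of the starting material charged, in north-west
* final target, as a percentage of the starting material charged, in west

Each flask is a stirred slurry: none of the solid reagent is in solution at the start. North-west receives third substrate by the feed, while west holds its whole dose from the start. I reckon by the pace g, the target at the last reading divided by the hours it took, as a fraction of the charge per hour. It is a mean with the slow early hours inside it, and it treats the target as apparent zero-order on the clock. Blue gives 0.00700 /h and ochre 0.00575 /h, so the pace reads lower with more second substrate, and each of these readings carries a scatter of 1.5 percentage points.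

On the straight line through these two, west at 3.00 mM has the pace 0.00650 /h and north-west at 5.00 mM has 0.00525 /h. So I expect 16.3% in west at 25 h and 21.0% in north-west at 40 h. Blue and ochre were both fed and west is not, so carrying the pace to west is my assumption. Please leave both running to their times. On this reckoning north-west's extra hours outweigh west's faster pace.

The forecast reckons by exposure to third substrate, since “the integral of its concentration reproduces both curves”. It gives 21% for north-west, 22% for west and the answer neither. We part on west, where it stands higher than I do.

The flasks give 22.6% in north-west and 14.6% in west, so north-west ends higher.

starting material + coupling partner → target (k = 0.160 /M/min); second substrate + coupling partner → second product (k = 0.220 /M/min); third substrate + coupling partner → third product (k = 0.0100 /M/min); solid reagent ⇌ coupling partner, rate k4*(cs4 - [coupling partner]) while solid is left; crystals form when [coupling partner] > cs4 (solubility = 4.90 mM, k = 4.60 × 10⁻⁴ /min) Coupling partner, which the solid reagent feeds, stands at 8.75 × 10⁻⁴ M in north-west at 40.0 h and at 8.96 × 10⁻⁴ M in west at 25.0 h. West's pace comes out at 0.00584 /h against my 0.00650 /h. Carried to the same west flask read at 4.0 d, my pace gives 62.4% of target, and that flask holds 60.8%.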